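Ring C is cut across two bonds, O1–C2 and C4–C4a. C4a is the only unsubstituted carbon of ring A and lies ortho to the phenolic O1, so O1–C8a–C4a is a 1,3-O,C-dinucleophile that matches the C2=C3–C4(=O) dielectrophile of a ring B cinnamoyl unit. The key step joins a hexasubstituted 2-bromophenol (ring A with prenyl, lavandulyl and two MOM ethers) to a ring B cinnamic Weinreb amide: bromine–lithium exchange at C4a, acylation, then a cinchona-thiourea-controlled 6-endo oxa-Michael closure in the same pot build ring C and set C2. Only O1 is free, so only the 8-lavandulyl-6-prenyl isomer can form.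

Key step: step 14

Remark: the side chain is built from (S)-lavandulol; its descriptor becomes R in the aryl compounds only because CH2–aryl ranks below isopropenyl whereas CH2OH ranks above it, and no bond to that center is ever touched.

Step 1
Reactants: 1 (4S)-4-benzyl-1,3-oxazolidin-2-one; 2 3-methylbut-2-enoyl chloride
Product: 3 (4S)-4-benzyl-3-(3-methylbut-2-enoyl)-1,3-oxazolidin-2-one
Conditions: n-BuLi, THF, −78 °C; then 2, −78 to 0 °C
Reagents that add atoms: none
Why: N-acylation of the lithiated Evans oxazolidinone by an acid chloride is a standard imide formation that leaves the auxiliary stereocenter untouched.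

Step 2
Reactants: 3 (4S)-4-benzyl-3-(3-methylbut-2-enoyl)-1,3-oxazolidin-2-one; 4 1-bromo-3-methylbut-2-ene (prenyl bromide)
Product: 6 (4S)-4-benzyl-3-[(2S)-5-methyl-2-(prop-1-en-2-yl)hex-4-enoyl]-1,3-oxazolidin-2-one, via sodium dienolate 5 (not isolated)
Conditions: NaN(SiMe3)2, THF, −78 °C; then 4, −78 to −40 °C
Reagents that add atoms: none
Why: Evans asymmetric alkylation in its deconjugative form, in which γ-deprotonation gives the chelated Z-dienolate that reacts with the allylic bromide at the α-carbon on the face away from the benzyl group, so the (4S)-auxiliary should set the new center as 2S while the alkene moves into the isopropenyl position.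

Step 3
Reactants: 6 (4S)-4-benzyl-3-[(2S)-5-methyl-2-(prop-1-en-2-yl)hex-4-enoyl]-1,3-oxazolidin-2-one
Product: 7 (2S)-5-methyl-2-(prop-1-en-2-yl)hex-4-en-1-ol ((S)-lavandulol)
Conditions: LiBH4, H2O (1 equiv), Et2O, 0 °C
Reagents that add atoms: none
Why: Reductive cleavage of the Evans imide by LiBH4 attacks only the exocyclic acyl carbonyl and should give the primary alcohol with the α-stereocenter and both alkenes intact, the auxiliary being recovered.

Step 4
Reactants: 7 (2S)-5-methyl-2-(prop-1-en-2-yl)hex-4-en-1-ol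
Product: 8 (2S)-5-methyl-2-(prop-1-en-2-yl)hex-4-en-1-yl trifluoromethanesulfonate
Conditions: Tf2O, 2,6-lutidine, CH2Cl2, −78 °C; cold filtration through silica, used at once
Reagents that add atoms: trifluoromethanesulfonic anhydride, O=S(=O)(OS(=O)(=O)C(F)(F)F)C(F)(F)F
Why: O-Sulfonylation of the unhindered primary alcohol with triflic anhydride and a hindered pyridine base gives an alkyl triflate reactive enough for the later alkylation of a crowded aryllithium, without touching the stereocenter.

Step 5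
Reactants: 9 benzene-1,3,5-triol (phloroglucinol)
Product: 10 3,5-bis(methoxymethoxy)phenol
Conditions: NaH (2.0 equiv), MOMCl (2.0 equiv), DMF, 0 °C
Reagents that add atoms: chloromethyl methyl ether, COCCl
Why: Williamson-type O-alkylation of the phenoxides with the chloromethyl ether is statistical at this stoichiometry, and the wanted bis-ether is separated by chromatography from the mono- and tris-ethers.

Step 6
Reactants: 10 3,5-bis(methoxymethoxy)phenol
Product: 11 [3,5-bis(methoxymethoxy)phenoxy]tri(propan-2-yl)silane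
Conditions: NaH, i-Pr3SiCl, THF, 0 °C to rt
Reagents that add atoms: chlorotri(propan-2-yl)silane, CC(C)[Si](Cl)(C(C)C)C(C)C
Why: Silylation of the sodium phenoxide gives a bulky aryl silyl ether that marks O1 as the one oxygen to be freed later and, unlike the MOM ethers, does not direct lithium to its neighbours.

Step 7
Reactants: 11 [3,5-bis(methoxymethoxy)phenoxy]tri(propan-2-yl)silane
Product: 12 [2,4,6-tribromo-3,5-bis(methoxymethoxy)phenoxy]tri(propan-2-yl)silane
Conditions: NBS (3.1 equiv), MeCN, 0 °C to rt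
Reagents that add atoms: N-bromosuccinimide, O=C1CCC(=O)N1Br
Why: Electrophilic aromatic bromination takes all three ring carbons, each ortho or para to three oxygen donors, and is placed before any alkene enters the molecule.

Step 8
Reactants: 12 [2,4,6-tribromo-3,5-bis(methoxymethoxy)phenoxy]tri(propan-2-yl)silane; 4 1-bromo-3-methylbut-2-ene
Product: 14 [2,6-dibromo-3,5-bis(methoxymethoxy)-4-(3-methylbut-2-en-1-yl)phenoxy]tri(propan-2-yl)silane, via aryllithium 13 (not isolated)
Conditions: n-BuLi (1.05 equiv), THF, −78 °C; CuBr·SMe2 (10 mol%), 4, −78 to 0 °C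
Reagents that add atoms: none
Why: Bromine–lithium exchange under thermodynamic control should select the bromine flanked by two chelating MOM ethers (the silyl ether does not coordinate), and copper-catalysed allylic substitution of prenyl bromide by the aryl nucleophile then gives the linear prenyl arene.

Step 9
Reactants: 14 [2,6-dibromo-3,5-bis(methoxymethoxy)-4-(3-methylbut-2-en-1-yl)phenoxy]tri(propan-2-yl)silane; 8 (2S)-5-methyl-2-(prop-1-en-2-yl)hex-4-en-1-yl trifluoromethanesulfonate
Product: 16 [2-bromo-3,5-bis(methoxymethoxy)-4-(3-methylbut-2-en-1-yl)-6-[(2R)-5-methyl-2-(prop-1-en-2-yl)hex-4-en-1-yl]phenoxy]tri(propan-2-yl)silane, via aryllithium 15 (not isolated)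
Conditions: n-BuLi (1.0 equiv), THF, −78 °C; then 8 (1.3 equiv), −78 to −30 °C
Reagents that add atoms: none
Why: Single bromine–lithium exchange of the symmetric dibromide followed by SN2 alkylation with the primary triflate at −78 °C, faster than a 1,3-shift of silicon to carbon, should attach the side chain without touching its stereocenter (now named 2R) and leave the last bromine at the future C4a.

Step 10
Reactants: 16 [2-bromo-3,5-bis(methoxymethoxy)-4-(3-methylbut-2-en-1-yl)-6-[(2R)-5-methyl-2-(prop-1-en-2-yl)hex-4-en-1-yl]phenoxy]tri(propan-2-yl)silane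
Product: 17 2-bromo-3,5-bis(methoxymethoxy)-4-(3-methylbut-2-en-1-yl)-6-[(2R)-5-methyl-2-(prop-1-en-2-yl)hex-4-en-1-yl]phenol
Conditions: Bu4NF, THF, 0 °C
Reagents that add atoms: none
Why: Fluoride-mediated desilylation cleaves only the Si–O bond and frees O1, while the MOM ethers, the aryl bromide and the alkenes are inert to Bu4NF.

Step 11
Reactants: 18 5-methoxybenzene-1,3-diol (5-methoxyresorcinol)
Product: 19 1-methoxy-3,5-bis(methoxymethoxy)benzene
Conditions: NaH, MOMCl, DMF, 0 °C to rt
Reagents that add atoms: chloromethyl methyl ether, COCCl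
Why: Williamson-type O-alkylation of both phenols with the chloromethyl ether gives the bis-MOM ether, the methyl ether being unaffected.

Step 12
Reactants: 19 1-methoxy-3,5-bis(methoxymethoxy)benzene
Product: 21 4-methoxy-2,6-bis(methoxymethoxy)benzaldehyde, via aryllithium 20 (not isolated)
Conditions: n-BuLi, TMEDA, THF, 0 °C; then DMF; aqueous NH4Cl
Reagents that add atoms: N,N-dimethylformamide, CN(C)C=O
Why: Directed ortho-metalation should take place at the carbon between the two MOM ethers, the best-coordinated site, and formylation of the aryllithium with DMF gives the aldehyde.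

Step 13
Reactants: 21 4-methoxy-2,6-bis(methoxymethoxy)benzaldehyde; 22 diethyl {2-[methoxy(methyl)amino]-2-oxoethyl}phosphonate
Product: 23 (2E)-N-methoxy-3-[4-methoxy-2,6-bis(methoxymethoxy)phenyl]-N-methylprop-2-enamide
Conditions: NaH, THF, 0 °C to rt
Reagents that add atoms: none
Why: Horner–Wadsworth–Emmons olefination with the stabilised Weinreb amide phosphonate should give the E-enamide, and the basic conditions leave the acetals untouched.

Step 14
Reactants: 17 2-bromo-3,5-bis(methoxymethoxy)-4-(3-methylbut-2-en-1-yl)-6-[(2R)-5-methyl-2-(prop-1-en-2-yl)hex-4-en-1-yl]phenol; 23 (2E)-N-methoxy-3-[4-methoxy-2,6-bis(methoxymethoxy)phenyl]-N-methylprop-2-enamide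
Product: 26 (2S)-5,7-bis(methoxymethoxy)-2-[4-methoxy-2,6-bis(methoxymethoxy)phenyl]-6-(3-methylbut-2-en-1-yl)-8-[(2R)-5-methyl-2-(prop-1-en-2-yl)hex-4-en-1-yl]-2,3-dihydro-4H-chromen-4-one, via dilithio phenoxide 24 (not isolated), via chalcone 25 (not isolated)
Conditions: n-BuLi (1.05 equiv) then t-BuLi (2.1 equiv), THF, −78 °C; 23, −78 to −20 °C; AcOH quench, swap to toluene (salts filtered off); quinidine-derived 9-amino-9-deoxy-epi thiourea with a 3,5-bis(trifluoromethyl)phenyl group (20 mol%), rt, one pot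
Reagents that add atoms: none
Why: Deprotonation and bromine–lithium exchange give the C4a-lithiated phenoxide 24, whose carbanion adds 1,2 to the Weinreb amide (chelated adduct, no over-addition, 1,4-attack blocked by the two ortho MOM ethers of ring B), and the acid quench releases chalcone 25 with the new C4–C4a bond (aryllithium acylation). A bifunctional cinchona thiourea then closes ring C by intramolecular oxa-Michael addition of O1 to C2 in a 6-endo-trig mode, the known organocatalytic biomimetic cyclisation of 2'-hydroxychalcones. The thiourea binds the enone carbonyl while the quinuclidine delivers the phenol to one face of C2, so the catalyst and not the remote side-chain center controls C2; the quinidine-derived catalyst is proposed for the 2S sense, and its quinine-derived pseudoenantiomer is at hand should the sense prove opposite. Regiochemistry needs only O1 to be free, which the MOM ether on O5 secures, so no 6-lavandulyl-8-prenyl isomer can form. The fully substituted ring A twists the carbonyl out of conjugation and so should favour closure over the open chalcone. The alkenes and acetals are inert to every reagent used.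

Step 15
Reactants: 26 (2S)-5,7-bis(methoxymethoxy)-2-[4-methoxy-2,6-bis(methoxymethoxy)phenyl]-6-(3-methylbut-2-en-1-yl)-8-[(2R)-5-methyl-2-(prop-1-en-2-yl)hex-4-en-1-yl]-2,3-dihydro-4H-chromen-4-one
Product: 27 (2S)-2-(2,6-dihydroxy-4-methoxyphenyl)-5,7-dihydroxy-6-(3-methylbut-2-en-1-yl)-8-[(2R)-5-methyl-2-(prop-1-en-2-yl)hex-4-en-1-yl]-2,3-dihydro-4H-chromen-4-one (CNP0301909.2)
Conditions: HCl (3 M aq), MeOH, 40 °C
Reagents that add atoms: none
Why: Acid-catalysed transacetalisation in methanol should remove the four MOM ethers as dimethoxymethane without involving either stereocenter, since C2 epimerises mainly through base-induced ring opening and the side-chain center bears no acidic hydrogen, while the mild temperature limits addition of the freed phenols to the alkenes.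

Compound list
1 | (4S)-4-benzyl-1,3-oxazolidin-2-one | O=C1N[C@@H](Cc2ccccc2)CO1 | starting material
2 | 3-methylbut-2-enoyl chloride | CC(C)=CC(=O)Cl | starting material
3 | (4S)-4-benzyl-3-(3-methylbut-2-enoyl)-1,3-oxazolidin-2-one | CC(C)=CC(=O)N1[C@@H](Cc2ccccc2)COC1=O | intermediate
4 | 1-bromo-3-methylbut-2-ene (prenyl bromide) | CC(C)=CCBr | starting material
5 | sodium (Z)-dienolate of 3 | [Na+].[O-]/C(=C\C(C)=C)N1[C@@H](Cc2ccccc2)COC1=O | intermediate
6 | (4S)-4-benzyl-3-[(2S)-5-methyl-2-(prop-1-en-2-yl)hex-4-enoyl]-1,3-oxazolidin-2-one | CC(C)=CC[C@@H](C(C)=C)C(=O)N1[C@@H](Cc2ccccc2)COC1=O | intermediate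
7 | (2S)-5-methyl-2-(prop-1-en-2-yl)hex-4-en-1-ol ((S)-lavandulol) | CC(C)=CC[C@H](CO)C(C)=C | intermediate
8 | (2S)-5-methyl-2-(prop-1-en-2-yl)hex-4-en-1-yl trifluoromethanesulfonate | CC(C)=CC[C@H](COS(=O)(=O)C(F)(F)F)C(C)=C | intermediate
9 | benzene-1,3,5-triol (phloroglucinol) | Oc1cc(O)cc(O)c1 | starting material
10 | 3,5-bis(methoxymethoxy)phenol | COCOc1cc(O)cc(OCOC)c1 | intermediate
11 | [3,5-bis(methoxymethoxy)phenoxy]tri(propan-2-yl)silane | COCOc1cc(OCOC)cc(O[Si](C(C)C)(C(C)C)C(C)C)c1 | intermediate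
12 | [2,4,6-tribromo-3,5-bis(methoxymethoxy)phenoxy]tri(propan-2-yl)silane | COCOc1c(Br)c(OCOC)c(Br)c(O[Si](C(C)C)(C(C)C)C(C)C)c1Br | intermediate
13 | [3,5-dibromo-2,6-bis(methoxymethoxy)-4-{[tri(propan-2-yl)silyl]oxy}phenyl]lithium | [Li]c1c(OCOC)c(Br)c(O[Si](C(C)C)(C(C)C)C(C)C)c(Br)c1OCOC | intermediate
14 | [2,6-dibromo-3,5-bis(methoxymethoxy)-4-(3-methylbut-2-en-1-yl)phenoxy]tri(propan-2-yl)silane | CC(C)=CCc1c(OCOC)c(Br)c(O[Si](C(C)C)(C(C)C)C(C)C)c(Br)c1OCOC | intermediate
15 | [3-bromo-4,6-bis(methoxymethoxy)-5-(3-methylbut-2-en-1-yl)-2-{[tri(propan-2-yl)silyl]oxy}phenyl]lithium | [Li]c1c(OCOC)c(CC=C(C)C)c(OCOC)c(Br)c1O[Si](C(C)C)(C(C)C)C(C)C | intermediate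
16 | [2-bromo-3,5-bis(methoxymethoxy)-4-(3-methylbut-2-en-1-yl)-6-[(2R)-5-methyl-2-(prop-1-en-2-yl)hex-4-en-1-yl]phenoxy]tri(propan-2-yl)silane | CC(C)=CC[C@H](Cc1c(OCOC)c(CC=C(C)C)c(OCOC)c(Br)c1O[Si](C(C)C)(C(C)C)C(C)C)C(C)=C | intermediate
17 | 2-bromo-3,5-bis(methoxymethoxy)-4-(3-methylbut-2-en-1-yl)-6-[(2R)-5-methyl-2-(prop-1-en-2-yl)hex-4-en-1-yl]phenol | CC(C)=CC[C@H](Cc1c(OCOC)c(CC=C(C)C)c(OCOC)c(Br)c1O)C(C)=C | intermediate
18 | 5-methoxybenzene-1,3-diol (5-methoxyresorcinol) | COc1cc(O)cc(O)c1 | starting material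
19 | 1-methoxy-3,5-bis(methoxymethoxy)benzene | COCOc1cc(OC)cc(OCOC)c1 | intermediate
20 | [4-methoxy-2,6-bis(methoxymethoxy)phenyl]lithium | [Li]c1c(OCOC)cc(OC)cc1OCOC | intermediate
21 | 4-methoxy-2,6-bis(methoxymethoxy)benzaldehyde | COCOc1cc(OC)cc(OCOC)c1C=O | intermediate
22 | diethyl {2-[methoxy(methyl)amino]-2-oxoethyl}phosphonate | CCOP(=O)(CC(=O)N(C)OC)OCC | starting material
23 | (2E)-N-methoxy-3-[4-methoxy-2,6-bis(methoxymethoxy)phenyl]-N-methylprop-2-enamide | COCOc1cc(OC)cc(OCOC)c1/C=C/C(=O)N(C)OC | intermediate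
24 | lithium 2-lithio-3,5-bis(methoxymethoxy)-4-(3-methylbut-2-en-1-yl)-6-[(2R)-5-methyl-2-(prop-1-en-2-yl)hex-4-en-1-yl]phenoxide | CC(C)=CC[C@H](Cc1c(OCOC)c(CC=C(C)C)c(OCOC)c([Li])c1O[Li])C(C)=C | intermediate
25 | (2E)-1-[2-hydroxy-4,6-bis(methoxymethoxy)-5-(3-methylbut-2-en-1-yl)-3-[(2R)-5-methyl-2-(prop-1-en-2-yl)hex-4-en-1-yl]phenyl]-3-[4-methoxy-2,6-bis(methoxymethoxy)phenyl]prop-2-en-1-one | CC(C)=CC[C@H](Cc1c(OCOC)c(CC=C(C)C)c(OCOC)c(C(=O)/C=C/c2c(OCOC)cc(OC)cc2OCOC)c1O)C(C)=C | intermediate
26 | (2S)-5,7-bis(methoxymethoxy)-2-[4-methoxy-2,6-bis(methoxymethoxy)phenyl]-6-(3-methylbut-2-en-1-yl)-8-[(2R)-5-methyl-2-(prop-1-en-2-yl)hex-4-en-1-yl]-2,3-dihydro-4H-chromen-4-one | C=C(C)[C@H](CC=C(C)C)Cc1c(OCOC)c(CC=C(C)C)c(OCOC)c2c1O[C@H](c1c(OCOC)cc(OC)cc1OCOC)CC2=O | intermediate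
27 | (2S)-2-(2,6-dihydroxy-4-methoxyphenyl)-5,7-dihydroxy-6-(3-methylbut-2-en-1-yl)-8-[(2R)-5-methyl-2-(prop-1-en-2-yl)hex-4-en-1-yl]-2,3-dihydro-4H-chromen-4-one | C=C(C)[C@H](CC=C(C)C)Cc1c(O)c(CC=C(C)C)c(O)c2c1O[C@H](c1c(O)cc(OC)cc1O)CC2=O | target

Total step count: 15.
Longest linear sequence: 8 steps (steps 5, 6, 7, 8, 9, 10, 14, 15; the side-chain branch 1, 2, 3, 4, 9, 10, 14, 15 is equally long).

Steps most likely to fail

Step 14. What may go wrong: poor facial selectivity or slow turnover in the catalysed ring closure at the crowded C2, so that both C2 epimers form. Fallback: the sequence sets out from chalcone 25, isolated after the acid quench of step 14. Unselective closure with NaOAc in EtOH at reflux should give 26 together with its C2 epimer, the (2R)-flavanone F1. Asymmetric transfer hydrogenation under kinetic resolution with Cp*RhCl(TsDPEN), using the ligand antipode that reduces the 2R ketone faster, in HCO2H/Et3N and EtOAc at rt, should turn F1 into the cis-(2R,4R)-flavan-4-ol F2 while 26 stays a ketone. Chromatography then returns the route at 26.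

Step 15. What may go wrong: acid-driven addition of the freed phenols to the prenyl or isopropenyl alkenes, or epimerisation at C2 by ring opening. Fallback: the sequence sets out from 26 and avoids protic acid. Et3SiOTf with 2,2'-bipyridyl in CH2Cl2 at 0 °C should exchange the four aryl MOM ethers for silyl ethers and give the tetrakis(triethylsilyl) ether F5. Buffered fluoride (Et3N·3HF, THF, 0 °C) then frees the phenols and returns the route at 27.

Step 9. What may go wrong: slow SN2 at the crowded aryllithium, with elimination of the triflate or migration of silicon from oxygen to carbon taking over. Fallback: the polarity is reversed, setting out from alcohol 7 and dibromide 14. I2, PPh3 and imidazole convert 7 into (S)-lavandulyl iodide F3. Zn dust with LiCl in THF gives the lavandulylzinc iodide F4. Negishi coupling of F4 with 14 (14 in excess to favour single coupling) under Pd(OAc)2 and CPhos should give 16, where the route is rejoined.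

Further compounds
F1 | step 14 | (2R)-5,7-bis(methoxymethoxy)-2-[4-methoxy-2,6-bis(methoxymethoxy)phenyl]-6-(3-methylbut-2-en-1-yl)-8-[(2R)-5-methyl-2-(prop-1-en-2-yl)hex-4-en-1-yl]-2,3-dihydro-4H-chromen-4-one | C=C(C)[C@H](CC=C(C)C)Cc1c(OCOC)c(CC=C(C)C)c(OCOC)c2c1O[C@@H](c1c(OCOC)cc(OC)cc1OCOC)CC2=O
F2 | step 14 | (2R,4R)-5,7-bis(methoxymethoxy)-2-[4-methoxy-2,6-bis(methoxymethoxy)phenyl]-6-(3-methylbut-2-en-1-yl)-8-[(2R)-5-methyl-2-(prop-1-en-2-yl)hex-4-en-1-yl]-3,4-dihydro-2H-chromen-4-ol | C=C(C)[C@H](CC=C(C)C)Cc1c(OCOC)c(CC=C(C)C)c(OCOC)c2c1O[C@@H](c1c(OCOC)cc(OC)cc1OCOC)C[C@H]2O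
F3 | step 9 | (3S)-3-(iodomethyl)-2,6-dimethylhepta-1,5-diene ((S)-lavandulyl iodide) | CC(C)=CC[C@H](CI)C(C)=C
F4 | step 9 | [(2S)-5-methyl-2-(prop-1-en-2-yl)hex-4-en-1-yl]zinc iodide | CC(C)=CC[C@H](C[Zn]I)C(C)=C
F5 | step 15 | (2S)-2-{4-methoxy-2,6-bis[(triethylsilyl)oxy]phenyl}-6-(3-methylbut-2-en-1-yl)-8-[(2R)-5-methyl-2-(prop-1-en-2-yl)hex-4-en-1-yl]-5,7-bis[(triethylsilyl)oxy]-2,3-dihydro-4H-chromen-4-one | C=C(C)[C@H](CC=C(C)C)Cc1c(O[Si](CC)(CC)CC)c(CC=C(C)C)c(O[Si](CC)(CC)CC)c2c1O[C@H](c1c(O[Si](CC)(CC)CC)cc(OC)cc1O[Si](CC)(CC)CC)CC2=O
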